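**Plan** (chain numbering: C1 = benzylic carbon, C17 = terminal methyl)
- Cuts: first the two phenol O–Si bonds. Then C9–C10 (vinyl CH to CH2) together with C7–C8, which gives a 7‑arylheptyl metal (C1–C7), acetylene (C8, C9) and (S)‑1,2‑epoxyoctane (C10–C17). Last, the aryl–C1 bond.
- Enabling feature: C11(OH)–C10H2–C9H=C8H is a homoallylic alcohol whose cis olefin carbons carry only H besides the chain. O/C11/C10 therefore map onto a terminal oxirane, and C8/C9 map onto HC≡CH after a syn carbocupration.
- Forward order: no ring is built, since the benzene ring is bought as 5‑bromoresorcinol. It is silylated, joined to C1–C7 by a copper‑catalysed Grignard coupling, and Br is exchanged for I. One flask then runs Li → Cu → acetylene → epoxide, and fluoride frees the phenols.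
- Stereochemistry: C11 (S) comes from a hydrolytic kinetic resolution of racemic 1,2‑epoxyoctane, and its C–O bond is never broken. The Z olefin comes from syn addition to acetylene and retention in the C9–C10 coupling.

Key step: step 5

Remark: C11 is S (OH > C10 > C12 > H), the opposite sense to the carbinol of natural ricinoleic acid, so the (S)‑oxirane is required. In step 5 one alkenyl ligand per copper is counted as transferred.

**Step 1**
Reactants: 1 (±)-1,2-epoxyoctane (racemic 2-hexyloxirane)
Product: 2 (S)-1,2-epoxyoctane [(S)-2-hexyloxirane]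
Conditions: (S,S)-(salen)Co(OAc) (0.5 mol %; salen = N,N'-bis(3,5-di-tert-butylsalicylidene)cyclohexane-1,2-diamine dianion), H2O (0.55 equiv), minimal THF, 0 °C → rt; distillation
Reagents that add atoms: none
Why: Jacobsen hydrolytic kinetic resolution, in which the (S,S)-cobalt salen catalyst hydrates the R enantiomer of a terminal alkyl oxirane much faster than the S enantiomer, so the unreacted (S)-epoxide, which holds the only stereocentre of the target, should distil off in high enantiomeric purity from the non-volatile diol.

**Step 2**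
Reactants: 3 5-bromoresorcinol (5-bromobenzene-1,3-diol)
Product: 4 1-bromo-3,5-bis(triisopropylsilyloxy)benzene
Conditions: TIPSCl (2.3 equiv), imidazole (5 equiv), DMF, rt
Reagents that add atoms: triisopropylsilyl chloride, CC(C)[Si](Cl)(C(C)C)C(C)C
Why: Standard phenol silylation (silyl chloride and imidazole in DMF), with TIPS chosen because it withstands Grignard, organolithium and cuprate reagents, directs ring lithiation poorly, and leaves with fluoride under conditions harmless to a cis olefin and a secondary alcohol.

**Step 3**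
Reactants: 4 1-bromo-3,5-bis(triisopropylsilyloxy)benzene; 5 1,7-dibromoheptane
Product: 7 1-(7-bromoheptyl)-3,5-bis(triisopropylsilyloxy)benzene, via arylmagnesium bromide 6 (not isolated)
Conditions: Mg, THF, reflux; then added to 5 (3 equiv), Li2CuCl4 (3 mol %), THF, 0 °C → rt; surplus 5 distilled off
Reagents that add atoms: none
Why: Kochi-type copper-catalysed cross-coupling of an aryl Grignard reagent with a primary alkyl bromide, in which the threefold excess of the symmetrical dibromide should hold back the second substitution.

**Step 4**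
Reactants: 7 1-(7-bromoheptyl)-3,5-bis(triisopropylsilyloxy)benzene
Product: 8 1-(7-iodoheptyl)-3,5-bis(triisopropylsilyloxy)benzene
Conditions: NaI (3 equiv), acetone, reflux
Reagents that add atoms: sodium iodide, [Na+].[I-]
Why: Finkelstein halide exchange driven by precipitation of NaBr from acetone, needed because only the primary iodide undergoes clean halogen–lithium exchange with t-BuLi.

**Step 5**
Reactants: 8 1-(7-iodoheptyl)-3,5-bis(triisopropylsilyloxy)benzene; 9 acetylene; 2 (S)-1,2-epoxyoctane
Product: 13 5-[(8Z,11S)-11-hydroxyheptadec-8-enyl]-1,3-bis(triisopropylsilyloxy)benzene, via alkyllithium 10 (not isolated), via lithium dialkylcuprate 11 (not isolated), via lithium bis[(Z)-alkenyl]cuprate 12 (not isolated)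
Conditions: 8 (2.0 equiv), t-BuLi (4.0 equiv), pentane/Et2O 3:2, –78 °C; CuBr·SMe2 (1.0 equiv), Et2O, –40 °C; 9 (2.0 equiv, measured, acetone-free), –50 → –25 °C; 2 (1.0 equiv), BF3·OEt2 (1.0 equiv), –78 → –50 °C; aq NH4Cl/NH3
Reagents that add atoms: none
Why: Iodine–lithium exchange and transmetalation give the Gilman cuprate 11, whose two C–Cu bonds add syn across acetylene (Normant carbocupration), so that copper and the C1–C7 chain end up cis on C9=C8 in 12. The alkenyl ligand then attacks the BF3-activated oxirane in an SN2 manner at the unsubstituted carbon C10 with retention of the olefin geometry, which forms C9–C10; the closest known reaction type is the BF3-promoted opening of terminal epoxides by (Z)-dialkenylcuprates made from acetylene. No ring is closed and no new sp3 stereocentre is created: the C11–O bond is never broken, so the S configuration of 2 is carried over unchanged, and the Z geometry is controlled only by the syn addition and by the configurational stability of the alkenylcopper at low temperature. The step needs a single insertion (secured by two equivalents of acetylene and a ceiling of –25 °C, where the less reactive alkenylcuprate should not add to a second acetylene), carbometalation in preference to deprotonation of acetylene (secured by Et2O as the solvent), and attack at the terminal carbon (secured by the hexyl group that shields C11). The bulky TIPS ethers resist organolithium reagents and are poor directors of ring lithiation, so 10 should not be consumed by the arene.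

**Step 6**
Reactants: 13 5-[(8Z,11S)-11-hydroxyheptadec-8-enyl]-1,3-bis(triisopropylsilyloxy)benzene
Product: 14 5-[(8Z,11S)-11-hydroxyheptadec-8-enyl]benzene-1,3-diol (target)
Conditions: TBAF (2.2 equiv), AcOH (2.2 equiv), THF, 0 °C, under argon
Reagents that add atoms: none
Why: Fluoride-induced cleavage of aryl silyl ethers driven by the strong Si–F bond, buffered with acetic acid so that the air-sensitive resorcinolate is protonated at once and neither the Z olefin nor C11 is touched.

**Compound list**
1 | (±)-1,2-epoxyoctane | CCCCCCC1CO1 | starting material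
2 | (S)-1,2-epoxyoctane | CCCCCC[C@H]1CO1 | intermediate
3 | 5-bromoresorcinol | Oc1cc(O)cc(Br)c1 | starting material
4 | 1-bromo-3,5-bis(triisopropylsilyloxy)benzene | Brc1cc(O[Si](C(C)C)(C(C)C)C(C)C)cc(O[Si](C(C)C)(C(C)C)C(C)C)c1 | intermediate
5 | 1,7-dibromoheptane | BrCCCCCCCBr | starting material
6 | 3,5-bis(triisopropylsilyloxy)phenylmagnesium bromide | Br[Mg]c1cc(O[Si](C(C)C)(C(C)C)C(C)C)cc(O[Si](C(C)C)(C(C)C)C(C)C)c1 | intermediate
7 | 1-(7-bromoheptyl)-3,5-bis(triisopropylsilyloxy)benzene | BrCCCCCCCc1cc(O[Si](C(C)C)(C(C)C)C(C)C)cc(O[Si](C(C)C)(C(C)C)C(C)C)c1 | intermediate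
8 | 1-(7-iodoheptyl)-3,5-bis(triisopropylsilyloxy)benzene | ICCCCCCCc1cc(O[Si](C(C)C)(C(C)C)C(C)C)cc(O[Si](C(C)C)(C(C)C)C(C)C)c1 | intermediate
9 | acetylene | C#C | starting material
10 | 7-[3,5-bis(triisopropylsilyloxy)phenyl]heptyllithium | [Li]CCCCCCCc1cc(O[Si](C(C)C)(C(C)C)C(C)C)cc(O[Si](C(C)C)(C(C)C)C(C)C)c1 | intermediate
11 | lithium bis{7-[3,5-bis(triisopropylsilyloxy)phenyl]heptyl}cuprate | [Li+].[Cu-](CCCCCCCc1cc(O[Si](C(C)C)(C(C)C)C(C)C)cc(O[Si](C(C)C)(C(C)C)C(C)C)c1)CCCCCCCc1cc(O[Si](C(C)C)(C(C)C)C(C)C)cc(O[Si](C(C)C)(C(C)C)C(C)C)c1 | intermediate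
12 | lithium bis{(Z)-9-[3,5-bis(triisopropylsilyloxy)phenyl]non-1-enyl}cuprate | [Li+].[Cu-](/C=C\CCCCCCCc1cc(O[Si](C(C)C)(C(C)C)C(C)C)cc(O[Si](C(C)C)(C(C)C)C(C)C)c1)/C=C\CCCCCCCc1cc(O[Si](C(C)C)(C(C)C)C(C)C)cc(O[Si](C(C)C)(C(C)C)C(C)C)c1 | intermediate
13 | 5-[(8Z,11S)-11-hydroxyheptadec-8-enyl]-1,3-bis(triisopropylsilyloxy)benzene | CCCCCC[C@H](O)C/C=C\CCCCCCCc1cc(O[Si](C(C)C)(C(C)C)C(C)C)cc(O[Si](C(C)C)(C(C)C)C(C)C)c1 | intermediate
14 | 5-[(8Z,11S)-11-hydroxyheptadec-8-enyl]benzene-1,3-diol | CCCCCC[C@H](O)C/C=C\CCCCCCCc1cc(O)cc(O)c1 | target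

Total step count: 6. Longest linear sequence: 5 (steps 2, 3, 4, 5, 6). Step 1 is the side branch.

**Steps most likely to fail**

Step 5. Three things may go wrong:
- Acetylene may protonate the cuprate instead of being carbometalated.
- A second acetylene may insert if the flask warms.
- The alkenyl ligand may transfer too slowly, while the Lewis acid rearranges the oxirane.

The fallback sets out from 2 and 8 and comes back at 13. It builds C9–C10 at the alkyne oxidation level. Epoxide 2 is opened at C10 with commercial lithium acetylide–ethylenediamine complex in DMSO to give (S)-dec-1-yn-4-ol F1. Double deprotonation with n-BuLi (2 equiv) in THF/DMPU gives its dilithio derivative F2. F2 is alkylated on carbon by iodide 8 to 5-[(11S)-11-hydroxyheptadec-8-ynyl]-1,3-bis(triisopropylsilyloxy)benzene F3. Semihydrogenation over Pd/CaCO3 poisoned with Pb(OAc)2 and quinoline (Lindlar conditions) then gives 13.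

Step 3. Three things may go wrong:
- Substitution may occur at both ends of the dibromide.
- The aryl Grignard reagent may homocouple.
- Separation from the surplus dibromide may be laborious.

The fallback sets out from 4 and comes back at 8, so step 4 is skipped as well. Sonogashira coupling of 4 with commercial hept-6-yn-1-ol (PdCl2(PPh3)2, CuI, Et3N, 70 °C) gives 7-[3,5-bis(triisopropylsilyloxy)phenyl]hept-6-yn-1-ol F4. Full hydrogenation (H2, Pd/C, EtOAc) gives 7-[3,5-bis(triisopropylsilyloxy)phenyl]heptan-1-ol F5. Appel-type iodination (I2, PPh3, imidazole, CH2Cl2) gives 8.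

Step 1. The resolution may stall through reduction of the catalyst to divalent cobalt, or through poor mixing of water with the lipophilic epoxide. The enantiomeric purity would then be incomplete, and no later step can raise it.

The fallback sets out from 1 and comes back at 2. It replaces the resolution by an asymmetric reduction. Opening of 1 with LiCl/AcOH in THF gives racemic 1-chlorooctan-2-ol F6. Oxidation (NaOCl, catalytic TEMPO, KBr, CH2Cl2/H2O) gives 1-chlorooctan-2-one F7. A ketoreductase of anti-Prelog selectivity (NADPH, isopropanol recycling) gives (S)-1-chlorooctan-2-ol F8. Aqueous NaOH then closes the oxirane onto the CH2Cl carbon without touching the stereocentre, giving 2.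

**Further compounds**
F1 | step 5 | (S)-dec-1-yn-4-ol | CCCCCC[C@H](O)CC#C
F2 | step 5 | dilithio derivative of (S)-dec-1-yn-4-ol (lithium alkoxide and lithium acetylide) | CCCCCC[C@H](O[Li])CC#C[Li]
F3 | step 5 | 5-[(11S)-11-hydroxyheptadec-8-ynyl]-1,3-bis(triisopropylsilyloxy)benzene | CCCCCC[C@H](O)CC#CCCCCCCCc1cc(O[Si](C(C)C)(C(C)C)C(C)C)cc(O[Si](C(C)C)(C(C)C)C(C)C)c1
F4 | step 3 | 7-[3,5-bis(triisopropylsilyloxy)phenyl]hept-6-yn-1-ol | OCCCCCC#Cc1cc(O[Si](C(C)C)(C(C)C)C(C)C)cc(O[Si](C(C)C)(C(C)C)C(C)C)c1
F5 | step 3 | 7-[3,5-bis(triisopropylsilyloxy)phenyl]heptan-1-ol | OCCCCCCCc1cc(O[Si](C(C)C)(C(C)C)C(C)C)cc(O[Si](C(C)C)(C(C)C)C(C)C)c1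
F6 | step 1 | racemic 1-chlorooctan-2-ol | CCCCCCC(O)CCl
F7 | step 1 | 1-chlorooctan-2-one | CCCCCCC(=O)CCl
F8 | step 1 | (S)-1-chlorooctan-2-ol | CCCCCC[C@H](O)CCl
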